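**Plan**
1. Numbering used throughout: C1 ring ketone, C2 (OMe) and C3 (aryl) the ring alkene, C4 spiro carbon, C5 the carbon bearing OMe and aryl, C6 epoxide CH2, O7 epoxide oxygen.
2. Retrosynthetic cuts, in order: O7–C6 (oxirane to a C4 tertiary chlorohydrin), O–C5 (methoxy to C5–H), the ring bond C3–C4. In the open chain follow C5–C4 (C-acylation), C1–C5 (Weinreb ketone synthesis) and C2=C3 (aldol–elimination).
3. Enabling feature: in the cyclopentenone ring the C1 carbonyl sits between the enol-ether alkene C2=C3 and the C5–C4 bond, and C4 carries oxygen. With C3–C4 opened, C3–C2–C1–C5–C4 is a 2-methoxy divinyl ketone whose second alkene is the enol of a chloromethyl ketone. C3 and C4 are therefore the two ends of a 4π system, and O7 is the former ketone oxygen.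
4. Forward order: both aryl units come from 4-hydroxybenzaldehyde. The chain is joined C2=C3, then C1–C5, then C5–C4. The carbocycle closes in step 8 and the oxirane in the last step.
5. Stereochemistry: C4 comes from catalyst-controlled conrotation (Sc(OTf)3–pybox) on the single reactive enol geometry. C5 comes from substrate control, oxygen reaching the planar C5 enolate anti to the C4 silyl ether. The oxirane closure touches neither centre.

Key step: step 8

Remark on the ligand: the sense of induction of the scandium–pybox complex on this new substrate type cannot be derived from a model. The two enantiomers of indane-pybox are equally available, and the choice is settled on the first run by an anomalous-dispersion X-ray analysis of chlorine-containing 18 or 19, the (4R) series being required.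

Remark on protecting groups: the phenols are carried as TIPS ethers, which tolerate amide bases, DBU, Grignard reagents and Lewis acids better than TBS ethers.

Remark on the chlorine: it is kept because it raises the electrophilicity of the C4 terminus, cannot chelate scandium, and is the leaving group of the final closure.

Remark on descriptors: the C4 descriptor changes R, S, R along the route only because CIP priorities change. The spatial arrangement is constant.

**Step 1**
Reactants: 1 4-hydroxybenzaldehyde
Product: 2 4-(triisopropylsilyloxy)benzaldehyde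
Conditions: iPr3SiCl, imidazole, DMF, rt
Reagents that add atoms: triisopropylsilyl chloride, CC(C)[Si](Cl)(C(C)C)C(C)C
Why: Imidazole-promoted O-silylation of a phenol, a routine protection that serves both aryl branches of the route.

**Step 2**
Reactants: 2 4-(triisopropylsilyloxy)benzaldehyde, 3 methyl methoxyacetate
Product: 7 methyl (Z)-2-methoxy-3-[4-(triisopropylsilyloxy)phenyl]prop-2-enoate, via lithium enolate 4 (not isolated), via lithium aldolate 5 (not isolated), via benzylic mesylate 6 (not isolated)
Conditions: LiN(SiMe3)2, THF, −78 °C; then 2; MsCl, −78 → 0 °C; DBU, 0 °C → rt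
Reagents that add atoms: none
Why: Lithium-enolate aldol addition, O-mesylation of the aldolate and DBU-induced E1cB elimination in one flask; the elimination passes through the ester enolate and should give the more stable Z alkene (aryl trans to the carbonyl), which later places the aryl group on the outside of the C3 terminus.

**Step 3**
Reactants: 7 methyl (Z)-2-methoxy-3-[4-(triisopropylsilyloxy)phenyl]prop-2-enoate
Product: 8 (Z)-N,2-dimethoxy-N-methyl-3-[4-(triisopropylsilyloxy)phenyl]prop-2-enamide
Conditions: MeNH(OMe)·HCl, iPrMgCl, THF, −20 → 0 °C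
Reagents that add atoms: N,O-dimethylhydroxylamine hydrochloride, CNOC.Cl
Why: Direct ester-to-Weinreb-amide aminolysis with the chloromagnesium amide, a non-hydrolytic exchange that leaves the aryl silyl ether and the alkene geometry untouched.

**Step 4**
Reactants: 2 4-(triisopropylsilyloxy)benzaldehyde
Product: 9 [4-(triisopropylsilyloxy)phenyl]methanol
Conditions: NaBH4, MeOH, 0 °C
Reagents that add atoms: none
Why: Borohydride reduction of an aromatic aldehyde.

**Step 5**
Reactants: 9 [4-(triisopropylsilyloxy)phenyl]methanol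
Product: 11 4-(triisopropylsilyloxy)benzyl chloride, via benzylic mesylate 10 (not isolated)
Conditions: MsCl, Et3N, CH2Cl2, 0 °C → rt
Reagents that add atoms: methanesulfonyl chloride, CS(=O)(=O)Cl
Why: Mesylation of an electron-rich benzylic alcohol followed by nucleophilic displacement of the labile mesylate by the chloride ion released in the same flask.

**Step 6**
Reactants: 11 4-(triisopropylsilyloxy)benzyl chloride, 8 (Z)-N,2-dimethoxy-N-methyl-3-[4-(triisopropylsilyloxy)phenyl]prop-2-enamide
Product: 13 (Z)-3-methoxy-1,4-bis[4-(triisopropylsilyloxy)phenyl]but-3-en-2-one, via benzylmagnesium chloride 12 (not isolated)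
Conditions: Mg turnings, THF, 0 °C (slow addition of 11); then 8, −20 → 0 °C; aq NH4Cl
Reagents that add atoms: none
Why: Grignard formation and Weinreb ketone synthesis; the chelated tetrahedral adduct stops over-addition, and 1,2-attack is the rule for unsaturated Weinreb amides, here reinforced by the donor-substituted, poorly electrophilic β-carbon.

**Step 7**
Reactants: 13 (Z)-3-methoxy-1,4-bis[4-(triisopropylsilyloxy)phenyl]but-3-en-2-one, 14 chloroacetyl chloride
Product: 16 (Z)-6-chloro-2-methoxy-1,4-bis[4-(triisopropylsilyloxy)phenyl]hex-1-ene-3,5-dione, via lithium enolate 15 (not isolated)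
Conditions: LiN(SiMe3)2 (2.1 equiv), toluene–THF, −78 °C; 14, −78 → −40 °C; AcOH quench at −78 °C
Reagents that add atoms: none
Why: Claisen-type C-acylation of a lithium enolate by an acid chloride in a weakly polar medium; 13 can enolise only at the benzylic C5 position, the fragile chloroacetyl unit enters as the cheap electrophile and never has to serve as an enolate (no Favorskii or Darzens path), no bromide salt is present to exchange the chloride, and the second equivalent of base stores 16 as the chelated lithium diketonate, whose oxygen cannot reach C6, until the cold acid quench.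

**Step 8**
Reactants: 16 (Z)-6-chloro-2-methoxy-1,4-bis[4-(triisopropylsilyloxy)phenyl]hex-1-ene-3,5-dione
Product: 18 (4R)-4-(chloromethyl)-4-hydroxy-2-methoxy-3,5-bis[4-(triisopropylsilyloxy)phenyl]cyclopent-2-en-1-one (C5 epimers), via Z-enol 17 (not isolated)
Conditions: Sc(OTf)3 (20 mol %), 2,6-bis[cis-3a,8a-dihydro-8H-indeno[1,2-d]oxazol-2-yl]pyridine (22 mol %, the appropriate enantiomer for (4R)-18), 3 Å MS, MeCN, 0 °C → rt
Reagents that add atoms: none
Why: Proposed new method: trivalent scandium held by the pybox ligand binds the C1 carbonyl oxygen and the C2 methoxy oxygen of the U-shaped conformer of Z-enol 17, the resulting pentadienyl cation C3–C2–C1–C5–C4 closes by thermal conrotatory 4π electrocyclization to join C3 to C4, and the oxyallyl cation (stabilised by OMe at C2 and by the silyloxyaryl group at C5) loses the only adjacent proton, C3–H, before the scandium dienolate is protonated at C5. The closest known reactions are the Sc(OTf)3–pybox Nazarov cyclization of 2-alkoxy-1,4-pentadien-3-ones and the Piancatelli rearrangement, in which a hydroxyl-bearing terminus (a protonated carbonyl) closes in the same conrotatory way and ends as the 4-hydroxyl of a cyclopentenone; the new element is a terminus supplied by the enol of a 1,3-diketone. The five-membered ring closes as an electrocyclization, formally 5-endo at both termini, and the enol is indispensable because direct attack of C3 on the keto form of C4 would be a disfavoured 5-(enolendo)-exo-trig process. C4, the only stereocentre that survives, depends on both the enol geometry and the sense of conrotation: the tautomers interconvert rapidly and only the Z-enol places the small OH rather than CH2Cl on the inside of the U next to the inside C3–H, while the twofold-symmetric ligand on the five-membered O1/OMe chelate selects one sense of rotation. The step needs C–C closure to prevail over 6-endo oxa-Michael attack of the enol oxygen on C3 and over storage of the catalyst as the six-membered diketone chelate (s-cis about C1–C5 and unable to close); the C2 methoxy group makes C3 nucleophilic rather than electrophilic, the chlorine makes C4 more electrophilic without offering a chelation site, and both side equilibria are reversible whereas proton loss from C3 drains the cation. C5 forms as an epimer mixture, which is of no consequence because it is planarised in step 10.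

**Step 9**
Reactants: 18 (4R)-4-(chloromethyl)-4-hydroxy-2-methoxy-3,5-bis[4-(triisopropylsilyloxy)phenyl]cyclopent-2-en-1-one
Product: 19 (4R)-4-(chloromethyl)-2-methoxy-4-(triethylsilyloxy)-3,5-bis[4-(triisopropylsilyloxy)phenyl]cyclopent-2-en-1-one (C5 epimers)
Conditions: Et3SiOTf, 2,6-lutidine, CH2Cl2, −78 → 0 °C
Reagents that add atoms: triethylsilyl trifluoromethanesulfonate, CC[Si](CC)(CC)OS(=O)(=O)C(F)(F)F
Why: Silyl triflate/lutidine silylation of a hindered tertiary alcohol, which blocks retro-aldol cleavage of C4–C5 (the path that would racemise C4) and installs the bulky group that differentiates the two faces of C5.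

**Step 10**
Reactants: 19 (4R)-4-(chloromethyl)-2-methoxy-4-(triethylsilyloxy)-3,5-bis[4-(triisopropylsilyloxy)phenyl]cyclopent-2-en-1-one
Product: 21 (4S,5R)-4-(chloromethyl)-5-hydroxy-2-methoxy-4-(triethylsilyloxy)-3,5-bis[4-(triisopropylsilyloxy)phenyl]cyclopent-2-en-1-one, via potassium dienolate 20 (not isolated)
Conditions: KN(SiMe3)2, THF, −78 °C; 2-(phenylsulfonyl)-3-phenyloxaziridine, −78 °C; aq NH4Cl
Reagents that add atoms: 2-(phenylsulfonyl)-3-phenyloxaziridine, O=S(=O)(N1OC1c1ccccc1)c1ccccc1
Why: Davis oxidation of an enolate; both C5 epimers converge on the planar dienolate 20, the bulky oxaziridine should reach C5 from the CH2Cl face anti to OSiEt3 and so set the C5 oxygen trans to the C4 oxygen, and loss of the poor silyloxide leaving group toward a cyclopentadienone is not expected at −78 °C.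

**Step 11**
Reactants: 21 (4S,5R)-4-(chloromethyl)-5-hydroxy-2-methoxy-4-(triethylsilyloxy)-3,5-bis[4-(triisopropylsilyloxy)phenyl]cyclopent-2-en-1-one
Product: 22 (4S,5R)-4-(chloromethyl)-2,5-dimethoxy-4-(triethylsilyloxy)-3,5-bis[4-(triisopropylsilyloxy)phenyl]cyclopent-2-en-1-one
Conditions: MeOTf, 2,6-di-tert-butyl-4-methylpyridine, CH2Cl2, rt → 40 °C
Reagents that add atoms: methyl trifluoromethanesulfonate, COS(=O)(=O)C(F)(F)F
Why: O-methylation of a hindered tertiary alcohol with methyl triflate and a non-nucleophilic pyridine base; no free alkoxide is formed, so neither oxetane closure onto the cis CH2Cl group nor an α-ketol shift can start, and the C5–O bond is not broken, so the configuration is retained.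

**Step 12**
Reactants: 22 (4S,5R)-4-(chloromethyl)-2,5-dimethoxy-4-(triethylsilyloxy)-3,5-bis[4-(triisopropylsilyloxy)phenyl]cyclopent-2-en-1-one
Product: 24 (3R,4R)-4,7-bis(4-hydroxyphenyl)-4,6-dimethoxy-1-oxaspiro[2.4]hept-6-en-5-one, via chlorohydrin alkoxide 23 (not isolated)
Conditions: Bu4NF (4 equiv), THF, 0 °C; cold aq NH4Cl
Reagents that add atoms: none
Why: Fluoride desilylation of all three silyl ethers, after which the tertiary C4 alkoxide displaces chloride in a 3-exo-tet Williamson closure; the C4–O7 bond and C5 are untouched, no enolisable position remains, and the brief cold, near-neutral work-up spares the acid-sensitive oxirane.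

**Compound list**
1 | 4-hydroxybenzaldehyde | O=Cc1ccc(O)cc1 | starting material
2 | 4-(triisopropylsilyloxy)benzaldehyde | O=Cc1ccc(O[Si](C(C)C)(C(C)C)C(C)C)cc1 | intermediate
3 | methyl methoxyacetate | COCC(=O)OC | starting material
4 | lithium enolate of methyl methoxyacetate | COC=C([O-])OC.[Li+] | intermediate
5 | lithium aldolate, methyl 2-methoxy-3-oxido-3-[4-(triisopropylsilyloxy)phenyl]propanoate (diastereomers) | COC(C(=O)OC)C([O-])c1ccc(O[Si](C(C)C)(C(C)C)C(C)C)cc1.[Li+] | intermediate
6 | methyl 2-methoxy-3-(methylsulfonyloxy)-3-[4-(triisopropylsilyloxy)phenyl]propanoate (diastereomers) | COC(C(=O)OC)C(OS(C)(=O)=O)c1ccc(O[Si](C(C)C)(C(C)C)C(C)C)cc1 | intermediate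
7 | methyl (Z)-2-methoxy-3-[4-(triisopropylsilyloxy)phenyl]prop-2-enoate | CO/C(=C\c1ccc(O[Si](C(C)C)(C(C)C)C(C)C)cc1)C(=O)OC | intermediate
8 | (Z)-N,2-dimethoxy-N-methyl-3-[4-(triisopropylsilyloxy)phenyl]prop-2-enamide | CO/C(=C\c1ccc(O[Si](C(C)C)(C(C)C)C(C)C)cc1)C(=O)N(C)OC | intermediate
9 | [4-(triisopropylsilyloxy)phenyl]methanol | OCc1ccc(O[Si](C(C)C)(C(C)C)C(C)C)cc1 | intermediate
10 | 4-(triisopropylsilyloxy)benzyl methanesulfonate | CS(=O)(=O)OCc1ccc(O[Si](C(C)C)(C(C)C)C(C)C)cc1 | intermediate
11 | 4-(triisopropylsilyloxy)benzyl chloride | ClCc1ccc(O[Si](C(C)C)(C(C)C)C(C)C)cc1 | intermediate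
12 | 4-(triisopropylsilyloxy)benzylmagnesium chloride | Cl[Mg]Cc1ccc(O[Si](C(C)C)(C(C)C)C(C)C)cc1 | intermediate
13 | (Z)-3-methoxy-1,4-bis[4-(triisopropylsilyloxy)phenyl]but-3-en-2-one | CO/C(=C\c1ccc(O[Si](C(C)C)(C(C)C)C(C)C)cc1)C(=O)Cc1ccc(O[Si](C(C)C)(C(C)C)C(C)C)cc1 | intermediate
14 | chloroacetyl chloride | ClCC(Cl)=O | starting material
15 | lithium enolate of 13 | CO/C(=C\c1ccc(O[Si](C(C)C)(C(C)C)C(C)C)cc1)C([O-])=Cc1ccc(O[Si](C(C)C)(C(C)C)C(C)C)cc1.[Li+] | intermediate
16 | (Z)-6-chloro-2-methoxy-1,4-bis[4-(triisopropylsilyloxy)phenyl]hex-1-ene-3,5-dione (racemic, enolisable) | CO/C(=C\c1ccc(O[Si](C(C)C)(C(C)C)C(C)C)cc1)C(=O)C(c1ccc(O[Si](C(C)C)(C(C)C)C(C)C)cc1)C(=O)CCl | intermediate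
17 | (1Z,4Z)-6-chloro-5-hydroxy-2-methoxy-1,4-bis[4-(triisopropylsilyloxy)phenyl]hexa-1,4-dien-3-one | CO/C(=C\c1ccc(O[Si](C(C)C)(C(C)C)C(C)C)cc1)C(=O)/C(c1ccc(O[Si](C(C)C)(C(C)C)C(C)C)cc1)=C(\O)CCl | intermediate
18 | (4R)-4-(chloromethyl)-4-hydroxy-2-methoxy-3,5-bis[4-(triisopropylsilyloxy)phenyl]cyclopent-2-en-1-one (C5 epimers) | COC1=C(c2ccc(O[Si](C(C)C)(C(C)C)C(C)C)cc2)[C@@](O)(CCl)C(c2ccc(O[Si](C(C)C)(C(C)C)C(C)C)cc2)C1=O | intermediate
19 | (4R)-4-(chloromethyl)-2-methoxy-4-(triethylsilyloxy)-3,5-bis[4-(triisopropylsilyloxy)phenyl]cyclopent-2-en-1-one (C5 epimers) | COC1=C(c2ccc(O[Si](C(C)C)(C(C)C)C(C)C)cc2)[C@@](O[Si](CC)(CC)CC)(CCl)C(c2ccc(O[Si](C(C)C)(C(C)C)C(C)C)cc2)C1=O | intermediate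
20 | potassium dienolate of 19 | COC1=C(c2ccc(O[Si](C(C)C)(C(C)C)C(C)C)cc2)[C@@](O[Si](CC)(CC)CC)(CCl)C(c2ccc(O[Si](C(C)C)(C(C)C)C(C)C)cc2)=C1[O-].[K+] | intermediate
21 | (4S,5R)-4-(chloromethyl)-5-hydroxy-2-methoxy-4-(triethylsilyloxy)-3,5-bis[4-(triisopropylsilyloxy)phenyl]cyclopent-2-en-1-one | COC1=C(c2ccc(O[Si](C(C)C)(C(C)C)C(C)C)cc2)[C@@](O[Si](CC)(CC)CC)(CCl)[C@](O)(c2ccc(O[Si](C(C)C)(C(C)C)C(C)C)cc2)C1=O | intermediate
22 | (4S,5R)-4-(chloromethyl)-2,5-dimethoxy-4-(triethylsilyloxy)-3,5-bis[4-(triisopropylsilyloxy)phenyl]cyclopent-2-en-1-one | COC1=C(c2ccc(O[Si](C(C)C)(C(C)C)C(C)C)cc2)[C@@](O[Si](CC)(CC)CC)(CCl)[C@](OC)(c2ccc(O[Si](C(C)C)(C(C)C)C(C)C)cc2)C1=O | intermediate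
23 | (4S,5R)-4-(chloromethyl)-4-hydroxy-3,5-bis(4-hydroxyphenyl)-2,5-dimethoxycyclopent-2-en-1-one (present as its tetrabutylammonium alkoxide) | COC1=C(c2ccc(O)cc2)[C@@](O)(CCl)[C@](OC)(c2ccc(O)cc2)C1=O | intermediate
24 | (3R,4R)-4,7-bis(4-hydroxyphenyl)-4,6-dimethoxy-1-oxaspiro[2.4]hept-6-en-5-one (CNP0504072.1) | COC1=C(c2ccc(O)cc2)[C@@]2(CO2)[C@](OC)(c2ccc(O)cc2)C1=O | target

**Totals**
Total step count: 12. Longest linear sequence: 10 steps (1, 2, 3, 6, 7, 8, 9, 10, 11, 12; the branch 1, 4, 5, 6 … 12 is equally long).

**Steps most likely to fail**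

Step 8. Several processes can defeat the closure.
- The catalyst may be tied up in the unreactive six-membered diketone chelate.
- The enol oxygen may add to C3 in a 6-endo oxa-Michael sense.
- The oxyallyl cation may undergo a semipinacol 1,2-shift from the carbinol carbon.
- The closure may be reversible, with erosion of enantiomeric purity.

The fallback makes the same C3–C4 bond by a polar aldol addition, using known chemistry. It sets out from 16 and comes back at 18.
- Aqueous HCl in THF hydrolyses the enol ether to 1-chloro-3,6-bis[4-(triisopropylsilyloxy)phenyl]hexane-2,4,5-trione F1, in which C3 has become an enolisable benzylic CH2 next to the C2 ketone.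
- Catalytic pyrrolidinium acetate turns the most electrophilic carbonyl (C2) into its enamine. C3 then adds to the C4 ketone in a favoured 5-(enolexo)-exo-trig aldol addition to give the diosphenol rac-4-(chloromethyl)-2,4-dihydroxy-3,5-bis[4-(triisopropylsilyloxy)phenyl]cyclopent-2-en-1-one F2.
- Me3SiCHN2 methylates only the acidic enol hydroxyl to give rac-4-(chloromethyl)-4-hydroxy-2-methoxy-3,5-bis[4-(triisopropylsilyloxy)phenyl]cyclopent-2-en-1-one F3.
- Because the two aryl groups are identical, the two diosphenol tautomers of F2 are mirror images at C4. The methylation therefore has no regiochemical issue, but no enantiomeric excess can be carried through F2.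
- F3 is separated by preparative HPLC on a chiral stationary phase, and its (4R) enantiomer is 18.

Step 10. Oxygen transfer from the bulky oxaziridine to the crowded tetrasubstituted enolate may be slow. The facial selectivity at planar C5 may be poor. The hindered carbinol may also resist the methylation of step 11.

The fallback forms the C5–O bond by nucleophilic capture of a cation instead of electrophilic oxygenation. It sets out from 19 and comes back at 22, bypassing 21.
- The enolate (LiN(SiMe3)2, THF, −78 °C) is intercepted by the small electrophile N-bromosuccinimide to give (4R)-5-bromo-4-(chloromethyl)-2-methoxy-4-(triethylsilyloxy)-3,5-bis[4-(triisopropylsilyloxy)phenyl]cyclopent-2-en-1-one F4.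
- AgOTf in MeOH–CH2Cl2 at −40 °C, buffered with 2,6-di-tert-butylpyridine, ionises F4 to the silyloxyaryl-stabilised cation, which methanol captures anti to OSiEt3.
- The buffer keeps the capture kinetic, because acid-catalysed re-ionisation would drift toward the epimer with the aryl group trans to the silyl ether.

Step 7. O-acylation may compete with C-acylation. The base may convert the acid chloride into a ketene. On warming, the diketonate oxygen may close onto C6.

The fallback replaces acylation by aldol addition and oxidation. It sets out from 13 and comes back at 16.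
- Lithium enolate 15 is added at −78 °C to freshly distilled anhydrous chloroacetaldehyde and quenched cold to give (Z)-6-chloro-5-hydroxy-2-methoxy-1,4-bis[4-(triisopropylsilyloxy)phenyl]hex-1-en-3-one F5 as a diastereomer mixture.
- Dess–Martin periodinane with NaHCO3 in CH2Cl2 oxidises F5 to the 1,3-diketone 16 under non-basic conditions.

**Further compounds**
F1 | step 8 | 1-chloro-3,6-bis[4-(triisopropylsilyloxy)phenyl]hexane-2,4,5-trione (racemic) | ClCC(=O)C(c1ccc(O[Si](C(C)C)(C(C)C)C(C)C)cc1)C(=O)C(=O)Cc1ccc(O[Si](C(C)C)(C(C)C)C(C)C)cc1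
F2 | step 8 | rac-4-(chloromethyl)-2,4-dihydroxy-3,5-bis[4-(triisopropylsilyloxy)phenyl]cyclopent-2-en-1-one | OC1=C(c2ccc(O[Si](C(C)C)(C(C)C)C(C)C)cc2)C(O)(CCl)C(c2ccc(O[Si](C(C)C)(C(C)C)C(C)C)cc2)C1=O
F3 | step 8 | rac-4-(chloromethyl)-4-hydroxy-2-methoxy-3,5-bis[4-(triisopropylsilyloxy)phenyl]cyclopent-2-en-1-one | COC1=C(c2ccc(O[Si](C(C)C)(C(C)C)C(C)C)cc2)C(O)(CCl)C(c2ccc(O[Si](C(C)C)(C(C)C)C(C)C)cc2)C1=O
F4 | step 10 | (4R)-5-bromo-4-(chloromethyl)-2-methoxy-4-(triethylsilyloxy)-3,5-bis[4-(triisopropylsilyloxy)phenyl]cyclopent-2-en-1-one (C5 epimers) | COC1=C(c2ccc(O[Si](C(C)C)(C(C)C)C(C)C)cc2)[C@@](O[Si](CC)(CC)CC)(CCl)C(Br)(c2ccc(O[Si](C(C)C)(C(C)C)C(C)C)cc2)C1=O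
F5 | step 7 | (Z)-6-chloro-5-hydroxy-2-methoxy-1,4-bis[4-(triisopropylsilyloxy)phenyl]hex-1-en-3-one (diastereomers) | CO/C(=C\c1ccc(O[Si](C(C)C)(C(C)C)C(C)C)cc1)C(=O)C(c1ccc(O[Si](C(C)C)(C(C)C)C(C)C)cc1)C(O)CCl
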